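**Retrosynthetic overview**
1. Target 21 ⇐ ketone 19 (C4 methylenation, O1 desilylation); its esters ⇐ 7α,8α,11-triol 18 ⇐ OsO4 on allylic acetate 17.
2. The C9–C11 and C12–C13 bonds, the C9 quaternary centre, C11 and the Δ7 alkene ⇐ one light-driven radical cascade between the O1-tethered vinylsilane of 13 and bromobutenolide 14, then Tamao oxidation.
3. Rings A and B are formed together (trans-decalin 13) by an intramolecular Diels–Alder reaction of trienone 12 (E-acetoxy-enone dienophile, 2,3-dimethyldiene).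
4. 12 ⇐ lactone 1 (L-glutamic acid series) by two Wittig olefinations, Weinreb opening, silylation and aza-enolate acylation; C1 is the only bought stereocentre and relays to all others.
5. Ring order: A and B in one step (step 7); the butenolide ring is bought and attached in step 8.

Assumption: clerodane numbering is used (ring A = C1–C5, C10; ring B = C5–C10; side chain C11–C16; methyls C17 on C8, C19 on C5, C20 on C9; C18 = exocyclic CH2 on C4), β is the decalin face carrying the C5 methyl and α the opposite face, and compounds 1, 2, 7, 9 and 14 are taken as commercially available.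

Step 1
Reactants: 1 (S)-5-(hydroxymethyl)dihydrofuran-2(3H)-one; 2 3-(triphenylphosphoranylidene)butan-2-one
Product: 4 (S)-5-[(E)-2-methyl-3-oxobut-1-en-1-yl]dihydrofuran-2(3H)-one, via aldehyde 3 (not isolated)
Conditions: IBX, DMSO, rt; then 2, rt → 40 °C
Reagents that add atoms: none
Why: IBX oxidation gives the configurationally fragile α-acyloxy aldehyde, which is trapped in the same flask by the ketone-stabilised ylide in an E-selective Wittig olefination, leaving the bought C1 stereocentre (S) untouched.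

Step 2
Reactants: 4 (S)-5-[(E)-2-methyl-3-oxobut-1-en-1-yl]dihydrofuran-2(3H)-one
Product: 5 (S)-5-[(E)-2,3-dimethylbuta-1,3-dien-1-yl]dihydrofuran-2(3H)-one
Conditions: Ph3PCH3Br, KOtBu, THF, 0 °C
Reagents that add atoms: methyltriphenylphosphonium bromide (C[P+](c1ccccc1)(c1ccccc1)c1ccccc1.[Br-])
Why: Wittig methylenation, in which the ylide attacks the conjugated methyl ketone much faster than the lactone, gives the 2,3-dimethyl-1,3-diene.

Step 3
Reactants: 5 (S)-5-[(E)-2,3-dimethylbuta-1,3-dien-1-yl]dihydrofuran-2(3H)-one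
Product: 6 (4S,5E)-4-hydroxy-N-methoxy-N,6,7-trimethylocta-5,7-dienamide
Conditions: MeNH(OMe)·HCl, iPrMgCl, THF, −20 → 0 °C
Reagents that add atoms: N,O-dimethylhydroxylamine hydrochloride (CNOC.Cl)
Why: Weinreb aminolysis of the γ-lactone by the magnesium amide opens the ring without touching the carbinol configuration.

Step 4
Reactants: 6 (4S,5E)-4-hydroxy-N-methoxy-N,6,7-trimethylocta-5,7-dienamide; 7 chloro(diphenyl)vinylsilane
Product: 8 (4S,5E)-4-{[diphenyl(vinyl)silyl]oxy}-N-methoxy-N,6,7-trimethylocta-5,7-dienamide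
Conditions: imidazole, CH2Cl2, 0 °C → rt
Reagents that add atoms: none
Why: Standard silylation of the secondary alcohol installs a group that protects O1 now and serves as the radical tether in step 8.

Step 5
Reactants: 8 (4S,5E)-4-{[diphenyl(vinyl)silyl]oxy}-N-methoxy-N,6,7-trimethylocta-5,7-dienamide; 9 propanal N,N-dimethylhydrazone
Product: 11 (6S,7E)-6-{[diphenyl(vinyl)silyl]oxy}-2,8,9-trimethyl-3-oxodeca-7,9-dienal (2-formyl ketone; largely enolised), via keto hydrazone 10 (not isolated)
Conditions: 9, LiN(iPr)2 (2.2 equiv), THF, 0 °C; 8, −78 → 0 °C; then aq. CuCl2, THF, pH 7 buffer, rt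
Reagents that add atoms: water (O)
Why: C-acylation of the lithium aza-enolate by the Weinreb amide (Corey–Enders hydrazone chemistry) stops at the ketone because the product is deprotonated, and neutral CuCl2-assisted hydrolysis frees the 2-formyl ketone without cleaving the silyl ether.

Step 6
Reactants: 11 (6S,7E)-6-{[diphenyl(vinyl)silyl]oxy}-2,8,9-trimethyl-3-oxodeca-7,9-dienal
Product: 12 (1E,6S,7E)-6-{[diphenyl(vinyl)silyl]oxy}-2,8,9-trimethyl-3-oxodeca-1,7,9-trien-1-yl acetate
Conditions: Ac2O, Et3N, DMAP (cat.), CH2Cl2, 0 °C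
Reagents that add atoms: acetic anhydride (CC(=O)OC(C)=O)
Why: O-acylation of the hydroxymethylene (enol) tautomer gives the enol acetate, whose E isomer (acetoxy trans to the acyl group) is expected to predominate by dipole minimisation and later fixes the cis C5-methyl/C6-acetoxy relationship.

Step 7
Reactants: 12 (1E,6S,7E)-6-{[diphenyl(vinyl)silyl]oxy}-2,8,9-trimethyl-3-oxodeca-1,7,9-trien-1-yl acetate
Product: 13 trans-fused octalone: 6β-acetoxy-1α-{[diphenyl(vinyl)silyl]oxy}-5β,8,9-trimethyl-10αH-Δ8(9)-octal-4-one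
Conditions: toluene (0.01 M), BHT (cat.), 150 °C, sealed tube
Reagents that add atoms: none
Why: Thermal type 1 intramolecular Diels–Alder reaction, in which allylic 1,3-strain against the C9 methyl puts H1 in the diene plane and the silyloxy group anti to the forming C5–C10 bond (1α, equatorial), the same methyl disfavours the cis-fused (tether-endo) transition state so that the 5β-Me/10α-H trans fusion results, and the E enol acetate delivers 6β-OAc.

Step 8
Reactants: 13 trans-fused octalone (as above); 14 4-bromofuran-2(5H)-one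
Product: 15 cyclic siloxane: 6β-acetoxy-5β,8,9β-trimethyl-10αH-Δ7-octal-4-one in which O1 (α) and C11 (on C9, α) are bridged by SiPh2 in a six-membered ring; C11 also bears H and CH2-(5-oxo-2,5-dihydrofuran-3-yl), configured as in the target
Conditions: 14 (1.5 equiv, syringe pump, 6 h), 10-phenylphenothiazine (5 mol %), 2,6-lutidine (2 equiv), MeCN (0.02 M), 390 nm LEDs, rt
Reagents that add atoms: none
Why: Proposed new method: the excited phenothiazine reduces 14 to bromide and a butenolid-4-yl (vinyl) radical that adds to the terminal carbon of the vinylsilane (C12–C13 bond); the resulting α-silyl radical at C11 closes 6-exo onto C9 from the α face, the only face the O1–Si tether can reach (C9–C11 bond, C20 left β), through a chair in which the C12 substituent lies pseudo-axial, anti to C20 and away from both Si-phenyl groups (sets C11); the tertiary C8 radical is then oxidised by the phenothiazine radical cation and the cation loses H7 to lutidine to give the Δ7 alkene; the closest known reaction types are the Stork–Nishiyama silicon-tethered radical cyclisation and photoredox radical–polar-crossover Heck-type alkene functionalisation, which have not been combined in an intermolecular vinyl-radical/tethered cyclisation onto a tetrasubstituted alkene.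

Step 9
Reactants: 15 cyclic siloxane (as above)
Product: 16 diol: 6β-acetoxy-1α-hydroxy-9α-[(1R)-1-hydroxy-2-(5-oxo-2,5-dihydrofuran-3-yl)ethyl]-5β,8,9β-trimethyl-10αH-Δ7-octal-4-one
Conditions: 30% H2O2, KF, KHCO3, THF/MeOH, rt
Reagents that add atoms: hydrogen peroxide (OO)
Why: Tamao–Kumada oxidation converts the C11–Si bond into C11–OH with retention of configuration and hydrolyses the Si–O1 bond, the bicarbonate conditions sparing acetate, ketone and butenolide.

Step 10
Reactants: 16 diol (as above)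
Product: 17 1-O-triethylsilyl ether of 16 (11-OH free)
Conditions: TESCl (1.05 equiv), imidazole, CH2Cl2, −20 °C
Reagents that add atoms: chlorotriethylsilane (CC[Si](Cl)(CC)CC)
Why: Site-selective silylation, because the equatorial ring hydroxyl at C1 is far less hindered than the neopentyl C11 carbinol next to the quaternary C9.

Step 11
Reactants: 17 1-O-triethylsilyl ether of 16
Product: 18 triol: 6β-acetoxy-7α,8α,11-trihydroxy-1α-triethylsilyloxy compound (8β-Me, 4-ketone, butenolide intact)
Conditions: OsO4 (5 mol %), NMO, acetone/H2O, rt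
Reagents that add atoms: osmium tetroxide (O=[Os](=O)(=O)=O); N-methylmorpholine N-oxide (C[N+]1([O-])CCOCC1); water (O)
Why: Upjohn dihydroxylation, in which OsO4 takes the electron-rich trisubstituted Δ7 alkene rather than the electron-poor butenolide and attacks the α face, anti to the axial β-methyls on C5 and C9 and to the allylic 6β-acetate (Kishi rule), giving the 7α,8α-cis-diol.

Step 12
Reactants: 18 triol (as above)
Product: 19 7,11-bis(isobutyrate) of 18 (8α-OH free, 1α-OTES, 4-ketone)
Conditions: (iPrCO)2O, DMAP, pyridine, CH2Cl2, 0 °C → rt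
Reagents that add atoms: isobutyric anhydride (CC(C)C(=O)OC(=O)C(C)C)
Why: DMAP-catalysed acylation esterifies the two secondary hydroxyls (O7 and O11) while the tertiary 8α-OH stays free, the low temperature limiting 6→7 acetyl migration.

Step 13
Reactants: 19 7,11-bis(isobutyrate) (as above)
Product: 21 target: (1S,5S,6S,7R,8S,9R,10R,11R)-6-acetoxy-1,8-dihydroxy-7,11-bis(isobutyryloxy)cleroda-4(18),13-dien-15,16-olide, via silyl ether 20 (not isolated)
Conditions: Zn, CH2Br2, TiCl4, THF/CH2Cl2, 0 °C → rt; then 1 M HCl, THF, rt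
Reagents that add atoms: dibromomethane (BrCBr)
Why: Lombardo (Takai–Lombardo) methylenation converts the hindered C4 ketone into the exocyclic methylene under non-basic conditions that tolerate esters and the butenolide, and the acidic quench cleaves the triethylsilyl ether to free the 1α-OH.

**Compound list**
1 | (S)-5-(hydroxymethyl)dihydrofuran-2(3H)-one | O=C1CC[C@@H](CO)O1 | starting material
2 | 3-(triphenylphosphoranylidene)butan-2-one | CC(=O)C(C)=P(c1ccccc1)(c1ccccc1)c1ccccc1 | starting material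
3 | (S)-5-oxotetrahydrofuran-2-carbaldehyde | O=C1CC[C@@H](C=O)O1 | intermediate
4 | (S)-5-[(E)-2-methyl-3-oxobut-1-en-1-yl]dihydrofuran-2(3H)-one | O=C1CC[C@@H](/C=C(\C)C(C)=O)O1 | intermediate
5 | (S)-5-[(E)-2,3-dimethylbuta-1,3-dien-1-yl]dihydrofuran-2(3H)-one | O=C1CC[C@@H](/C=C(\C)C(C)=C)O1 | intermediate
6 | (4S,5E)-4-hydroxy-N-methoxy-N,6,7-trimethylocta-5,7-dienamide | CON(C)C(=O)CC[C@H](O)/C=C(\C)C(C)=C | intermediate
7 | chloro(diphenyl)vinylsilane | C=C[Si](Cl)(c1ccccc1)c1ccccc1 | starting material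
8 | (4S,5E)-4-{[diphenyl(vinyl)silyl]oxy}-N-methoxy-N,6,7-trimethylocta-5,7-dienamide | CON(C)C(=O)CC[C@H](O[Si](C=C)(c1ccccc1)c1ccccc1)/C=C(\C)C(C)=C | intermediate
9 | propanal N,N-dimethylhydrazone | CCC=NN(C)C | starting material
10 | (6S,7E)-1-(2,2-dimethylhydrazinylidene)-6-{[diphenyl(vinyl)silyl]oxy}-2,8,9-trimethyldeca-7,9-dien-3-one (epimers at C2) | CN(C)N=CC(C)C(=O)CC[C@H](O[Si](C=C)(c1ccccc1)c1ccccc1)/C=C(\C)C(C)=C | intermediate
11 | (6S,7E)-6-{[diphenyl(vinyl)silyl]oxy}-2,8,9-trimethyl-3-oxodeca-7,9-dienal (enolised 2-formyl ketone) | O=CC(C)C(=O)CC[C@H](O[Si](C=C)(c1ccccc1)c1ccccc1)/C=C(\C)C(C)=C | intermediate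
12 | (1E,6S,7E)-6-{[diphenyl(vinyl)silyl]oxy}-2,8,9-trimethyl-3-oxodeca-1,7,9-trien-1-yl acetate | CC(=O)O/C=C(\C)C(=O)CC[C@H](O[Si](C=C)(c1ccccc1)c1ccccc1)/C=C(\C)C(C)=C | intermediate
13 | trans-fused octalone: 6β-acetoxy-1α-{[diphenyl(vinyl)silyl]oxy}-5β,8,9-trimethyl-10αH-Δ8(9)-octal-4-one | O=C1CC[C@H](O[Si](C=C)(c3ccccc3)c3ccccc3)[C@@H]2[C@]1(C)[C@H](OC(C)=O)CC(C)=C2C | intermediate
14 | 4-bromofuran-2(5H)-one | O=C1C=C(Br)CO1 | starting material
15 | cyclic siloxane: 6β-acetoxy-5β,8,9β-trimethyl-10αH-Δ7-octal-4-one with O1(α)–SiPh2–C11 ring; C11 (on C9α) bears CH2-(5-oxo-2,5-dihydrofuran-3-yl), configured as in the target | O=C1CC[C@H](O3)[C@@H]2[C@]1(C)[C@H](OC(C)=O)C=C(C)[C@@]2(C)[C@@H](CC4=CC(=O)OC4)[Si]3(c5ccccc5)c5ccccc5 | intermediate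
16 | diol: 6β-acetoxy-1α-hydroxy-9α-[(1R)-1-hydroxy-2-(5-oxo-2,5-dihydrofuran-3-yl)ethyl]-5β,8,9β-trimethyl-10αH-Δ7-octal-4-one | O=C1CC[C@H](O)[C@@H]2[C@]1(C)[C@H](OC(C)=O)C=C(C)[C@@]2(C)[C@@H](CC3=CC(=O)OC3)O | intermediate
17 | 1-O-triethylsilyl ether of 16 | O=C1CC[C@H](O[Si](CC)(CC)CC)[C@@H]2[C@]1(C)[C@H](OC(C)=O)C=C(C)[C@@]2(C)[C@@H](CC3=CC(=O)OC3)O | intermediate
18 | triol: 7α,8α-dihydroxy derivative of 17 (6β-OAc, 8β-Me, 11R-OH, 1α-OTES, 4-ketone) | O=C1CC[C@H](O[Si](CC)(CC)CC)[C@@H]2[C@]1(C)[C@H](OC(C)=O)[C@@H](O)[C@@](C)(O)[C@@]2(C)[C@@H](CC3=CC(=O)OC3)O | intermediate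
19 | 7,11-bis(isobutyrate) of 18 (8α-OH free) | O=C1CC[C@H](O[Si](CC)(CC)CC)[C@@H]2[C@]1(C)[C@H](OC(C)=O)[C@@H](OC(=O)C(C)C)[C@@](C)(O)[C@@]2(C)[C@@H](CC3=CC(=O)OC3)OC(=O)C(C)C | intermediate
20 | 1-O-triethylsilyl ether of the target | C=C1CC[C@H](O[Si](CC)(CC)CC)[C@@H]2[C@]1(C)[C@H](OC(C)=O)[C@@H](OC(=O)C(C)C)[C@@](C)(O)[C@@]2(C)[C@@H](CC3=CC(=O)OC3)OC(=O)C(C)C | intermediate
21 | (1S,5S,6S,7R,8S,9R,10R,11R)-6-acetoxy-1,8-dihydroxy-7,11-bis(isobutyryloxy)cleroda-4(18),13-dien-15,16-olide (1α-OH, 5β-Me, 6β-OAc, 7α-OiBu, 8α-OH, 8β-Me, 9β-Me, 10α-H) | C=C1CC[C@H](O)[C@@H]2[C@]1(C)[C@H](OC(C)=O)[C@@H](OC(=O)C(C)C)[C@@](C)(O)[C@@]2(C)[C@@H](CC1=CC(=O)OC1)OC(=O)C(C)C | target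

**Total step count:** 13. **Longest linear sequence:** 13 steps (from 1).

**Steps most likely to fail**

Step 8 (the new cascade). The α-silyl radical may be intercepted by 14 before it cyclises onto the tetrasubstituted alkene. C11 selectivity rests on a conformational argument only. The C8 cation could suffer a methyl shift from C9 or lose a proton from C17 instead of C7. Fallback with known two-electron chemistry, setting out from 13 and returning at 15: a Mizoroki–Heck coupling of the vinylsilane with 14 (Pd(OAc)2, PPh3, Et3N, MeCN, 70 °C) gives the (E)-2-(butenolidyl)vinylsilyl ether F1. A Me2AlCl-promoted type 1 intramolecular ene reaction then joins C9 to C11 and moves H7 to C12, giving 15 with the Δ7 alkene and the conjugated butenolide.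

Step 7 (cycloaddition with the acetoxy-enone dienophile). The β-acetoxy group lowers dienophilicity, the E/Z purity of 12 controls C6, and prolonged heating may cost the enol ester. Fallback with boron as a masked hydroxyl, setting out from 11 and returning at 13: enol triflation (PhNTf2, Et3N) gives the (E)-enol triflate F2. Miyaura borylation (B2pin2, PdCl2(dppf), KOAc) gives the (E)-β-boryl enone F3, a well-behaved dienophile. Its intramolecular Diels–Alder reaction (toluene, 110 °C) gives the 6β-boronate F4. NaBO3·4H2O oxidation with retention gives the 6β-alcohol F5, and Ac2O/pyridine returns 13.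

Step 13 (late methylenation of the hindered C4 ketone). The ketone sits between the quaternary C5 and a β-acetoxy carbon and may resist the zinc–titanium reagent or suffer Lewis-acid damage. Fallback by Peterson olefination, setting out from 19 and returning at 21: Me3SiCH2Li/CeCl3 (THF, −78 °C) adds selectively to the ketone to give the β-hydroxysilane F6. Aqueous HF in MeCN then effects the elimination and removes the triethylsilyl group, giving 21.

**Further compounds**
F1 | step 8 | (E)-2-(5-oxo-2,5-dihydrofuran-3-yl)vinyl(diphenyl)silyl ether of the 1α-alcohol of 13 | O=C1CC[C@H](O[Si](/C=C/C3=CC(=O)OC3)(c4ccccc4)c4ccccc4)[C@@H]2[C@]1(C)[C@H](OC(C)=O)CC(C)=C2C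
F2 | step 7 | (1E,6S,7E)-6-{[diphenyl(vinyl)silyl]oxy}-2,8,9-trimethyl-3-oxodeca-1,7,9-trien-1-yl trifluoromethanesulfonate | O=S(=O)(O/C=C(\C)C(=O)CC[C@H](O[Si](C=C)(c1ccccc1)c1ccccc1)/C=C(\C)C(C)=C)C(F)(F)F
F3 | step 7 | (1E,6S,7E)-6-{[diphenyl(vinyl)silyl]oxy}-2,8,9-trimethyl-1-(pinacolatoboryl)deca-1,7,9-trien-3-one | CC1(C)OB(/C=C(\C)C(=O)CC[C@H](O[Si](C=C)(c2ccccc2)c2ccccc2)/C=C(\C)C(C)=C)OC1(C)C
F4 | step 7 | 6β-(pinacolatoboryl) analogue of 13 | O=C1CC[C@H](O[Si](C=C)(c3ccccc3)c3ccccc3)[C@@H]2[C@]1(C)[C@H](B3OC(C)(C)C(C)(C)O3)CC(C)=C2C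
F5 | step 7 | 6β-hydroxy analogue of 13 | O=C1CC[C@H](O[Si](C=C)(c3ccccc3)c3ccccc3)[C@@H]2[C@]1(C)[C@H](O)CC(C)=C2C
F6 | step 13 | 4-hydroxy-4-(trimethylsilylmethyl) adduct of 19 (mixture at C4) | C[Si](C)(C)CC1(O)CC[C@H](O[Si](CC)(CC)CC)[C@@H]2[C@]1(C)[C@H](OC(C)=O)[C@@H](OC(=O)C(C)C)[C@@](C)(O)[C@@]2(C)[C@@H](CC3=CC(=O)OC3)OC(=O)C(C)C
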